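(The runs are simulated from invented constants, noise included.)

After 8.00 h the larch run holds 66.5% product and the alder run 1.2%, and these two flasks differ in their added ligand.

all flasks: substrate 0.050 M; gas 24 mM (held); free catalyst 0.14 mM
- larch: added ligand 0.074 mM; run made earlier
- alder: added ligand 2.4 mM; run made earlier
- Monday's: added ligand 0.060 mM; time 8.0 h
- Thursday's: added ligand 0.15 mM; time 8.0 h
- Tuesday's: added ligand 0.50 mM; time 8.0 h
- Wednesday's: added ligand 1.5 mM; time 8.0 h

| run | time / h | product / % | substrate / % |
|---|---|---|---|
| larch | 0.500 | 1.4 | 99.0 |
| larch | 1.50 | 6.9 | 94.2 |
| larch | 3.00 | 19.3 | 81.3 |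
| larch | 4.00 | 27.4 | 72.2 |
| larch | 6.00 | 46.9 | 52.7 |
| larch | 8.00 | 66.5 | 33.1 |
| alder | 0.667 | 0.4 | 99.2 |
| alder | 1.00 | 0.5 | 99.6 |
| alder | 2.00 | 0.2 | 98.9 |
| alder | 3.00 | 0.4 | 98.9 |
| alder | 5.00 | 0.9 | 99.9 |
| alder | 8.00 | 1.2 | 99.5 |

(scatter of a reading: 0.5 percentage points)

- at the start none of the gas is in solution
- "hardly changes" means that all values lie within two and a half points (for a concentration: within two and a half percent of the largest)

- amount of product at the end, in percent of the substrate charged for Monday's, Thursday's, Tuesday's, Wednesday's, in this order
- how that number moves from the first to the last of them (rises all the way / rises, then falls / falls all the way / hardly changes / falls, then rises)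

In powers of ten, the added ligand rises by 1.51 from larch to alder, while the product falls by 1.74. That is a steeper fall than plain inverse dependence, though the alder reading of 1.2% carries a scatter of 0.5 percentage points. A fall this steep suggests that the ligand removes catalyst one for one.

So we fold the charges into x, the ratio of added ligand to free catalyst charged: 0.429 for Monday's flask. If binding is tight, x below one leaves a free share of one minus x. Above one, the free share goes as a constant k divided by x minus one, where k measures how weakly the ligand binds. We suppose that end product follows the free share. The larch run, at 0.529, then gives the scale, and the alder run, at 17.1, gives k = 0.137.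

Our reckoning gives 80.6% for Monday's flask. For Tuesday's, at 3.57, it gives 7.53%, and for Wednesday's, at 10.7, 1.99%.

Was x enough? Above one it already needed k, and Thursday's flask, at 1.07, sits almost on equivalence, where neither limit serves. For that flask the full binding balance with k gives us a free share of 0.281, hence 39.6%.

The forecast says 77%, 34%, 6% and 1.7%, so falls all the way, on the ground “I assume free catalyst is the active form”. Our figures stand above these, with the same shape.

The flasks give 73.0%, 32.7%, 4.92% and 1.36%: falls all the way.

    free catalyst + added ligand ⇌ idle complex, settled at all times (K = 1.06 × 10⁵ M⁻¹)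
    substrate + catalyst intermediate A → catalyst intermediate B (k = 126 M⁻¹ s⁻¹)
    catalyst intermediate B → free catalyst + product (k = 3.30 s⁻¹)
    gas ⇌ coupling partner, rate k4*(csat - [coupling partner]) (kL = 1.26 × 10⁻⁴ s⁻¹)
    coupling partner + free catalyst → catalyst intermediate A (k = 1.41 M⁻¹ s⁻¹)

The association of free catalyst and added ligand to the idle complex is the main reason for the small product of Wednesday's flask: that flask gives 1.36% with it and 94.4% without it. In Monday's flask, at x = 0.429, free catalyst stands at 60.5% of the charge after 8.00 h, against the 57.1% that one minus x gives for tight binding. In Wednesday's flask, at x = 10.7, the idle complex holds 99.3% of the catalyst charged after 8.00 h, and free catalyst 0.688%.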